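**Plan**
- Retrosynthesis: the two sulfate S–O bonds are cut first, then the two aryl C–O bonds at ring A C3 and ring B C4 (back through C–B to C–H), and last the diaryl ether bond between ring A C1 and the ring B oxygen.
- Enabling feature: ring A is numbered from its ether carbon (C1; sulfate at C3, hydroxyl at C5) and ring B likewise (C1; hydroxyls at C2 and C6, sulfate at C4). In the tri-oxygenated diaryl ether core, the two sulfated carbons are the only C–H positions with no ortho substituent.
- Forward: no ring is built. Both benzene rings are bought and joined by an Ullmann ether coupling; the methyl ethers are exchanged for silyl ethers; one twofold iridium C–H borylation marks ring A C3 and ring B C4; oxidation, sulfation, desilylation and release of the acid form finish the route.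
- Stereochemistry: the target is achiral and has no stereocentre; the only selectivity needed is positional and comes from steric control in the borylation.

Key step: step 4

Remark: the target is drawn as the free bis(hydrogen sulfate). Aryl hydrogen sulfates keep best as salts, so the diammonium salt 11 is taken as the storable form and the free acid 12 is released from it only in the last step, cold and dilute.

**Route**

Step 1
Reactants: 1 2,6-dimethoxyphenol; 2 3-bromoanisole
Product: 3 1,3-dimethoxy-2-(3-methoxyphenoxy)benzene
Conditions: CuI (10 mol%), N,N-dimethylglycine hydrochloride (30 mol%), Cs2CO3, 1,4-dioxane, 100 °C, argon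
Reagents that add atoms: none
Why: Ullmann diaryl ether synthesis, in which the amino acid ligand should let the hindered but electron-rich 2,6-dimethoxyphenoxide displace the aryl bromide at moderate temperature while the methyl ethers stay inert.

Step 2
Reactants: 3 1,3-dimethoxy-2-(3-methoxyphenoxy)benzene
Product: 4 2-(3-hydroxyphenoxy)benzene-1,3-diol
Conditions: BBr3 (4.5 equiv), CH2Cl2, −78 °C to rt; then H2O, 0 °C
Reagents that add atoms: none
Why: BBr3 cleavage of aryl methyl ethers, in which bromide attacks the methyl carbon of each boron-complexed ether; the diaryl ether offers no sp3 carbon and should survive.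

Step 3
Reactants: 4 2-(3-hydroxyphenoxy)benzene-1,3-diol; 5 tert-butyldimethylsilyl chloride (3.6 equiv)
Product: 6 2-[3-(tert-butyldimethylsilyloxy)phenoxy]-1,3-bis(tert-butyldimethylsilyloxy)benzene
Conditions: imidazole (7 equiv), DMAP (cat.), DMF, rt
Reagents that add atoms: tert-butyldimethylsilyl chloride (second equivalent), CC(C)(C)[Si](C)(C)Cl; tert-butyldimethylsilyl chloride (third equivalent), CC(C)(C)[Si](C)(C)Cl
Why: imidazole-promoted silylation of phenols, in which each of the three hydroxyls takes one silyl group from 5 (one molecule stands among the reactants and the two further ones are entered as reagents); none of the hydroxyls has more than one ortho neighbour, so exhaustive silylation should proceed.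

Step 4
Reactants: 6 2-[3-(tert-butyldimethylsilyloxy)phenoxy]-1,3-bis(tert-butyldimethylsilyloxy)benzene; 7 bis(pinacolato)diboron (2.4 equiv)
Product: 8 2-[3-(tert-butyldimethylsilyloxy)-5-(4,4,5,5-tetramethyl-1,3,2-dioxaborolan-2-yl)phenoxy]-1,3-bis(tert-butyldimethylsilyloxy)-5-(4,4,5,5-tetramethyl-1,3,2-dioxaborolan-2-yl)benzene (boron at ring A C3 and ring B C4)
Conditions: [Ir(OMe)(cod)]2 (3 mol%), 4,4'-di-tert-butyl-2,2'-bipyridine (6 mol%), cyclohexane, 80 °C, argon
Reagents that add atoms: none
Why: Precatalyst, bipyridine ligand and B2pin2 form a trivalent iridium tris(boryl) complex that adds an aryl C–H bond oxidatively to give a pentavalent iridium aryl hydride, reductive elimination forms the C–B bond, and B2pin2 or HBpin restores the tris(boryl) species. The closest known reaction type is the sterically governed iridium-catalysed arene C–H borylation, in which 1,3-disubstituted benzenes react at C5 and 1,2,3-trisubstituted benzenes also at C5. No ring closes and no stereocentre forms; two C–B bonds are made, which later become the two sulfate C–O bonds. The step needs site selectivity among seven aryl C–H bonds: on ring A, C2 and C4 each lie ortho to one oxygen substituent and C6 lies between two, and on ring B, C3 and C5 each lie next to a silyloxy group, so only ring A C3 and ring B C4 have hydrogen on both sides. The bulky silyl groups and the 2,6-disubstituted aryloxy group widen this bias, and the alkyl C–H bonds of the silyl groups should not react with this bipyridine catalyst at 80 °C. The excess of B2pin2, with a second catalyst charge if needed, should carry the slower, more electron-rich ring B to full conversion.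

Step 5
Reactants: 8 the bis(pinacol boronate)
Product: 9 3-[2,6-bis(tert-butyldimethylsilyloxy)-4-hydroxyphenoxy]-5-(tert-butyldimethylsilyloxy)phenol
Conditions: Oxone (2KHSO5·KHSO4·K2SO4; 2.2 equiv KHSO5), acetone/H2O 1:1, 0 °C to rt, 10–15 min; then aq. NaHSO3
Reagents that add atoms: potassium peroxymonosulfate (active salt of Oxone), [K+].[O-]S(=O)(=O)OO
Why: oxidation of aryl boronic esters by a peroxide, with 1,2-shift of the aryl group from boron to oxygen and hydrolysis of the borate; the short contact time should spare the aryl silyl ethers and the electron-rich phenols.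

Step 6
Reactants: 9 3-[2,6-bis(tert-butyldimethylsilyloxy)-4-hydroxyphenoxy]-5-(tert-butyldimethylsilyloxy)phenol
Product: 10 bis(pyridinium) 3-[2,6-bis(tert-butyldimethylsilyloxy)-4-(sulfonatooxy)phenoxy]-5-(tert-butyldimethylsilyloxy)phenyl sulfate
Conditions: SO3·pyridine (6 equiv), pyridine, rt to 40 °C; then Sephadex LH-20, MeOH
Reagents that add atoms: sulfur trioxide–pyridine complex, O=S(=O)([O-])[n+]1ccccc1
Why: O-sulfation of phenols with a sulfur trioxide–amine complex; only the two phenols freed in step 5 are available, because the other three oxygens are silyl ethers, which tolerate dry pyridine.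

Step 7
Reactants: 10 the bis(pyridinium) tris-silyl bis-sulfate
Product: 11 diammonium 3-(2,6-dihydroxy-4-sulfonatooxyphenoxy)-5-hydroxyphenyl sulfate
Conditions: NH4F (15 equiv), MeOH, rt to 40 °C; evaporation; C18 reversed-phase desalting (H2O/MeOH)
Reagents that add atoms: ammonium fluoride, [NH4+].[F-]
Why: fluoride-mediated desilylation of aryl silyl ethers in a near-neutral medium to which sulfate monoester anions are inert; the ammonia set free replaces pyridine as counter-ion, and the silyl fluoride, pyridine and ammonia are volatile.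

Step 8
Reactants: 11 the diammonium salt
Product: 12 3-(2,6-dihydroxy-4-sulfooxyphenoxy)-5-hydroxyphenyl hydrogen sulfate (CNP0460023.0)
Conditions: Dowex 50WX8 (H+ form), H2O, 0–4 °C; eluate freeze-dried at once
Reagents that add atoms: none
Why: cation exchange on a sulfonic acid resin replaces ammonium by protons without touching the S–O ester bonds, provided the solution stays cold and dilute.

**Compound list**
1 | 2,6-dimethoxyphenol | COc1cccc(OC)c1O | starting material
2 | 3-bromoanisole | COc1cccc(Br)c1 | starting material
3 | 1,3-dimethoxy-2-(3-methoxyphenoxy)benzene | COc1cccc(Oc2c(OC)cccc2OC)c1 | intermediate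
4 | 2-(3-hydroxyphenoxy)benzene-1,3-diol | Oc1cccc(Oc2c(O)cccc2O)c1 | intermediate
5 | tert-butyldimethylsilyl chloride | CC(C)(C)[Si](C)(C)Cl | starting material
6 | 2-[3-(tert-butyldimethylsilyloxy)phenoxy]-1,3-bis(tert-butyldimethylsilyloxy)benzene | CC(C)(C)[Si](C)(C)Oc1cccc(Oc2c(O[Si](C)(C)C(C)(C)C)cccc2O[Si](C)(C)C(C)(C)C)c1 | intermediate
7 | bis(pinacolato)diboron | CC1(C)OB(OC1(C)C)B1OC(C)(C)C(C)(C)O1 | starting material
8 | bis(pinacol boronate) of 6 with boron at ring A C3 and ring B C4 | CC(C)(C)[Si](C)(C)Oc1cc(Oc2c(O[Si](C)(C)C(C)(C)C)cc(B3OC(C)(C)C(C)(C)O3)cc2O[Si](C)(C)C(C)(C)C)cc(B2OC(C)(C)C(C)(C)O2)c1 | intermediate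
9 | 3-[2,6-bis(tert-butyldimethylsilyloxy)-4-hydroxyphenoxy]-5-(tert-butyldimethylsilyloxy)phenol | CC(C)(C)[Si](C)(C)Oc1cc(O)cc(Oc2c(O[Si](C)(C)C(C)(C)C)cc(O)cc2O[Si](C)(C)C(C)(C)C)c1 | intermediate
10 | bis(pyridinium) 3-[2,6-bis(tert-butyldimethylsilyloxy)-4-(sulfonatooxy)phenoxy]-5-(tert-butyldimethylsilyloxy)phenyl sulfate | CC(C)(C)[Si](C)(C)Oc1cc(OS(=O)(=O)[O-])cc(Oc2c(O[Si](C)(C)C(C)(C)C)cc(OS(=O)(=O)[O-])cc2O[Si](C)(C)C(C)(C)C)c1.c1cc[nH+]cc1.c1cc[nH+]cc1 | intermediate
11 | diammonium 3-(2,6-dihydroxy-4-sulfonatooxyphenoxy)-5-hydroxyphenyl sulfate | [NH4+].[NH4+].[O-]S(=O)(=O)Oc1cc(O)cc(Oc2c(O)cc(OS(=O)(=O)[O-])cc2O)c1 | intermediate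
12 | 3-(2,6-dihydroxy-4-sulfooxyphenoxy)-5-hydroxyphenyl hydrogen sulfate | O=S(=O)(O)Oc1cc(O)cc(Oc2c(O)cc(OS(=O)(=O)O)cc2O)c1 | target

**Step count**
Total steps: 8. Longest linear sequence: 8 (1 to 12; the route is fully linear).

**Steps most likely to fail**

Step 4. The second borylation, on the electron-rich tri-oxygenated ring B, may stall, or boron may enter next to an oxygen substituent, leaving mixtures of mono-, bis- and misplaced boronates that are hard to separate. The fallback makes the same two C–B bonds from C–Cl bonds by palladium-catalysed Miyaura borylation. It sets out from 2,6-dimethoxyphenol (1) and returns at 8. Para-chlorination of 1 with SO2Cl2 in CH2Cl2 at 0 °C should give 4-chloro-2,6-dimethoxyphenol F1. Ullmann coupling of F1 with commercial 1-bromo-3-chloro-5-methoxybenzene F2 under the conditions of step 1, where only the C–Br bond should react, would give 5-chloro-2-(3-chloro-5-methoxyphenoxy)-1,3-dimethoxybenzene F3. BBr3 demethylation as in step 2 would give 5-chloro-2-(3-chloro-5-hydroxyphenoxy)benzene-1,3-diol F4, and silylation with 5 as in step 3 would give 5-chloro-2-[3-chloro-5-(tert-butyldimethylsilyloxy)phenoxy]-1,3-bis(tert-butyldimethylsilyloxy)benzene F5. Twofold borylation of F5 with 7, Pd2(dba)3, XPhos and KOAc in dioxane at 100 °C should then deliver 8.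

Step 8. Acid-catalysed hydrolysis of the aryl sulfate esters may set in inside the strongly acidic resin bed or while the free acid is concentrated. The fallback frees the acid by salt metathesis with exact stoichiometry instead of a resin. It sets out from 11 and returns at 12. Ba(OAc)2 (1 equiv) in water, followed by precipitation with ethanol, should give barium 3-(2,6-dihydroxy-4-sulfonatooxyphenoxy)-5-hydroxyphenyl sulfate F6. A suspension of F6 in ice water is treated with exactly one equivalent of dilute H2SO4, the BaSO4 is removed by centrifugation, and the cold dilute solution of 12 is freeze-dried.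

Step 6. Sulfation may stop at the monosulfate stage, and silyl ethers may be lost while the amphiphilic pyridinium salt, which cannot be chromatographed on silica, is handled. The fallback uses neutral, chromatographable protected sulfate diesters. It sets out from 9 and returns at 11. Treatment of 9 with 2,2,2-trichloroethyl chlorosulfate, Et3N and DMAP in THF at 0 °C should give 3-[2,6-bis(tert-butyldimethylsilyloxy)-4-(2,2,2-trichloroethoxysulfonyloxy)phenoxy]-5-(tert-butyldimethylsilyloxy)phenyl 2,2,2-trichloroethyl sulfate F7, purified on silica. Zinc dust and HCO2NH4 in MeOH at rt should remove both trichloroethyl groups by reductive elimination and give diammonium 3-[2,6-bis(tert-butyldimethylsilyloxy)-4-(sulfonatooxy)phenoxy]-5-(tert-butyldimethylsilyloxy)phenyl sulfate F8. NH4F in MeOH, as in step 7, would then give 11.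

Further compounds
F1 | step 4 | 4-chloro-2,6-dimethoxyphenol | COc1cc(Cl)cc(OC)c1O
F2 | step 4 | 1-bromo-3-chloro-5-methoxybenzene | COc1cc(Cl)cc(Br)c1
F3 | step 4 | 5-chloro-2-(3-chloro-5-methoxyphenoxy)-1,3-dimethoxybenzene | COc1cc(Cl)cc(Oc2c(OC)cc(Cl)cc2OC)c1
F4 | step 4 | 5-chloro-2-(3-chloro-5-hydroxyphenoxy)benzene-1,3-diol | Oc1cc(Cl)cc(Oc2c(O)cc(Cl)cc2O)c1
F5 | step 4 | 5-chloro-2-[3-chloro-5-(tert-butyldimethylsilyloxy)phenoxy]-1,3-bis(tert-butyldimethylsilyloxy)benzene | CC(C)(C)[Si](C)(C)Oc1cc(Cl)cc(Oc2c(O[Si](C)(C)C(C)(C)C)cc(Cl)cc2O[Si](C)(C)C(C)(C)C)c1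
F6 | step 8 | barium 3-(2,6-dihydroxy-4-sulfonatooxyphenoxy)-5-hydroxyphenyl sulfate | [Ba+2].[O-]S(=O)(=O)Oc1cc(O)cc(Oc2c(O)cc(OS(=O)(=O)[O-])cc2O)c1
F7 | step 6 | 3-[2,6-bis(tert-butyldimethylsilyloxy)-4-(2,2,2-trichloroethoxysulfonyloxy)phenoxy]-5-(tert-butyldimethylsilyloxy)phenyl 2,2,2-trichloroethyl sulfate | CC(C)(C)[Si](C)(C)Oc1cc(OS(=O)(=O)OCC(Cl)(Cl)Cl)cc(Oc2c(O[Si](C)(C)C(C)(C)C)cc(OS(=O)(=O)OCC(Cl)(Cl)Cl)cc2O[Si](C)(C)C(C)(C)C)c1
F8 | step 6 | diammonium 3-[2,6-bis(tert-butyldimethylsilyloxy)-4-(sulfonatooxy)phenoxy]-5-(tert-butyldimethylsilyloxy)phenyl sulfate | [NH4+].[NH4+].CC(C)(C)[Si](C)(C)Oc1cc(OS(=O)(=O)[O-])cc(Oc2c(O[Si](C)(C)C(C)(C)C)cc(OS(=O)(=O)[O-])cc2O[Si](C)(C)C(C)(C)C)c1
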